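**Retrosynthetic overview**
- The target is opened at C7–C8–C9 into a β-ring allylic chloride, CO and a C29 polyenyl stannane (carbonylative Stille); the stannane comes from syn-hydrostannation of a C29 enynol.
- The enynol comes from a Wittig reaction (C11'=C12') of the ε-ring C15 phosphonium salt with a C14 hydroxy-enynal, itself made from C10-dialdehyde by Takai iodo-olefination and Sonogashira coupling with propargyl alcohol.
- The ε-ring salt comes from a trans diol (3'R,6'R). The β-ring chloride comes from the cis diol: double-bond migration erases its C6 centre and a Mitsunobu reaction inverts its carbinol.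
- Both diols come from one CBS reduction and one LiAlH4 cleavage of a glycol-linked bis(cyclohexenone ester).
- Ring order: both six-membered rings are closed together, first, in a single twofold Robinson-type annulation of ethylene glycol bis(acetoacetate) with mesityl oxide; no ring is formed afterwards.

Assumption: the SMILES is read as all-E (3R,3'R,6'R)-siphonaxanthin, and ethane-1,2-diyl bis(3-oxobutanoate) is taken as a catalogue chemical (ethylene glycol diacetoacetate).

**Route**

Step 1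
Reactants: 1 mesityl oxide (4-methylpent-3-en-2-one, 3 equiv); 2 ethane-1,2-diyl bis(3-oxobutanoate)
Product: 5 ethane-1,2-diyl bis(2,6,6-trimethyl-4-oxocyclohex-2-ene-1-carboxylate) (C1 epimers), via bis-Michael adduct 3 (not isolated), via bis-ketol 4 (not isolated)
Conditions: ZnCl2 (0.5 equiv), n-heptane–toluene, reflux, Dean–Stark, 48 h
Reagents that add atoms: none
Why: Twofold Robinson-type annulation (Michael addition of each acetoacetate arm to mesityl oxide, then intramolecular aldol condensation), the known ZnCl2 route to the ethyl ester run on both arms of 2 so that both carbocycles close in one operation; the ester-bearing carbon forms without control and is sorted out in step 3.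

Step 2
Reactants: 5
Product: 6 ethane-1,2-diyl bis[(4R)-4-hydroxy-2,6,6-trimethylcyclohex-2-ene-1-carboxylate] (C1 epimers)
Conditions: (S)-2-methyl-CBS-oxazaborolidine (0.4 equiv), catecholborane (3 equiv), toluene, -78 °C; MeOH quench, aq. Na2CO3 wash
Reagents that add atoms: none
Why: Corey–Bakshi–Shibata reduction, 1,2-selective on the enone; the alkenyl flank acts as the large group, so the (S)-catalyst gives the 4R carbinol in both rings whatever the configuration at C1.

Step 3
Reactants: 6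
Product: 7 (1R,4R)-4-(hydroxymethyl)-3,5,5-trimethylcyclohex-2-en-1-ol (trans diol) and 8 (1R,4S)-4-(hydroxymethyl)-3,5,5-trimethylcyclohex-2-en-1-ol (cis diol)
Conditions: LiAlH4 (4 equiv), THF, 0 °C to rt; NaOH/H2O work-up; SiO2 chromatography separates 7 from 8 (about 1:1)
Reagents that add atoms: none
Why: Ester reduction with LiAlH4 releases both rings from the glycol linker; because the ester carbon was racemic and the carbinol is fixed as R, the product is two separable diastereomers, 7 with the 3'R,6'R pattern of the ε ring and 8, which feeds the β ring.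

Step 4
Reactants: 7
Product: 9 (1R,4R)-4-hydroxy-2,6,6-trimethylcyclohex-2-ene-1-carbaldehyde
Conditions: TEMPO (0.1 equiv), PhI(OAc)2 (1.1 equiv), CH2Cl2, 0 °C to rt; used at once
Reagents that add atoms: none
Why: TEMPO/PhI(OAc)2 oxidation is selective for the primary over the secondary allylic alcohol and is non-basic, so the α stereocentre and the β,γ double bond stay in place.

Step 5
Reactants: 9; 10 ethyl (2E)-4-(diethoxyphosphoryl)-3-methylbut-2-enoate
Product: 12 ethyl (2E,4E)-5-[(1R,4R)-4-hydroxy-2,6,6-trimethylcyclohex-2-en-1-yl]-3-methylpenta-2,4-dienoate, via lithiated phosphonate 11 (not isolated)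
Conditions: 10 (2.2 equiv), LiN(SiMe3)2 (2.2 equiv), THF, -78 °C; then 9, -78 to 0 °C
Reagents that add atoms: none
Why: Horner–Wadsworth–Emmons olefination with the stabilised vinylogous phosphonate anion gives the E C7'=C8' bond; the surplus anion only deprotonates the hydroxyl, and the low temperature protects the aldehyde α-centre from epimerisation.

Step 6
Reactants: 12
Product: 13 (1R,4R)-4-[(1E,3E)-5-hydroxy-3-methylpenta-1,3-dien-1-yl]-3,5,5-trimethylcyclohex-2-en-1-ol
Conditions: i-Bu2AlH (3.5 equiv), CH2Cl2, -78 °C; aq. KNaC4H4O6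
Reagents that add atoms: none
Why: 1,2-Reduction of the dienoate ester by i-Bu2AlH gives the primary allylic alcohol without touching the diene or the stereocentres.

Step 7
Reactants: 13
Product: 14 [(2E,4E)-5-[(1R,4R)-4-hydroxy-2,6,6-trimethylcyclohex-2-en-1-yl]-3-methylpenta-2,4-dien-1-yl]triphenylphosphonium bromide
Conditions: PPh3·HBr (1.05 equiv), MeOH, 0 °C to rt
Reagents that add atoms: triphenylphosphine hydrobromide, [Br-].c1ccc(cc1)[PH+](c1ccccc1)c1ccccc1
Why: Phosphonium salt formation through the pentadienyl cation (the standard preparation of C15 Wittig salts in carotenoid chemistry); the primary dienylic alcohol ionises far faster than the ring allylic alcohol, which keeps its configuration.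

Step 8
Reactants: 8
Product: 16 (4S)-4-hydroxy-2,6,6-trimethylcyclohex-1-ene-1-carbaldehyde, via cis hydroxy aldehyde 15 (not isolated)
Conditions: TEMPO (0.1 equiv), PhI(OAc)2 (1.1 equiv), CH2Cl2, 0 °C; then DBU (0.2 equiv), 0 °C, 1 h
Reagents that add atoms: none
Why: Selective TEMPO oxidation of the primary alcohol, then base-mediated isomerisation (α-cyclocitral to β-cyclocitral type) moves the double bond into the conjugated tetrasubstituted position and erases the former C1 centre; the carbinol is untouched and is now named S only because the CIP priorities of its ring neighbours change.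

Step 9
Reactants: 16
Product: 17 (1R)-4-formyl-3,5,5-trimethylcyclohex-3-en-1-yl benzoate
Conditions: PhCO2H (1.5 equiv), PPh3 (1.5 equiv), DIAD (1.5 equiv), toluene, -10 °C to rt
Reagents that add atoms: benzoic acid, OC(=O)c1ccccc1
Why: Mitsunobu reaction, SN2 at the homoallylic carbinol with inversion, gives the 3R configuration of the β ring.

Step 10
Reactants: 17
Product: 18 (1R)-4-(hydroxymethyl)-3,5,5-trimethylcyclohex-3-en-1-ol
Conditions: i-Bu2AlH (4.5 equiv), CH2Cl2, -78 to -20 °C; aq. KNaC4H4O6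
Reagents that add atoms: none
Why: i-Bu2AlH reduces the hindered enal 1,2 to the allylic alcohol and cleaves the benzoate in the same operation, leaving the inverted carbinol untouched.

Step 11
Reactants: 18
Product: 19 (1R)-4-(chloromethyl)-3,5,5-trimethylcyclohex-3-en-1-ol
Conditions: N-chlorosuccinimide (1.2 equiv), Me2S (1.3 equiv), CH2Cl2, -20 to 0 °C; used at once
Reagents that add atoms: N-chlorosuccinimide, ClN1C(=O)CCC1=O
Why: Corey–Kim chlorination converts only the primary allylic alcohol (alkoxysulfonium salt, then chloride displacement) and leaves the secondary ring alcohol free.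

Step 12
Reactants: 20 (2E,4E,6E)-2,7-dimethylocta-2,4,6-trienedial (3 equiv)
Product: 21 (2E,4E,6E,8E)-9-iodo-2,7-dimethylnona-2,4,6,8-tetraenal
Conditions: CHI3 (1 equiv), CrCl2 (6 equiv), THF–1,4-dioxane, 0 °C to rt, dark; excess 20 recovered
Reagents that add atoms: iodoform, IC(I)I
Why: Takai iodo-olefination of one aldehyde group (kept to mono-reaction by the excess of dialdehyde) gives the E vinyl iodide.

Step 13
Reactants: 21; 22 prop-2-yn-1-ol
Product: 23 (2E,4E,6E,8E)-12-hydroxy-2,7-dimethyldodeca-2,4,6,8-tetraen-10-ynal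
Conditions: Pd(PPh3)4 (0.03 equiv), CuI (0.06 equiv), Et3N, THF, rt, dark
Reagents that add atoms: none
Why: Sonogashira coupling of the vinyl iodide with the terminal alkyne, with retention of the E geometry.

Step 14
Reactants: 14; 23
Product: 25 (4E,6E,8E,10E,12E,14E,16E)-17-[(1R,4R)-4-hydroxy-2,6,6-trimethylcyclohex-2-en-1-yl]-6,11,15-trimethylheptadeca-4,6,8,10,12,14,16-heptaen-2-yn-1-ol, via phosphorus ylide 24 (not isolated)
Conditions: NaOMe (1.1 equiv), MeOH–CH2Cl2, -10 °C to rt; then n-heptane, reflux, 2 h (Z to E)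
Reagents that add atoms: none
Why: Wittig olefination of the polyenal with the semi-stabilised C15 ylide builds C11'=C12'; the E/Z mixture at the new bond is equilibrated thermally to the all-E polyene, as is usual for carotenoids.

Step 15
Reactants: 25
Product: 26 (2E,4E,6E,8E,10E,12E,14E,16E)-17-[(1R,4R)-4-hydroxy-2,6,6-trimethylcyclohex-2-en-1-yl]-6,11,15-trimethyl-2-(tributylstannyl)heptadeca-2,4,6,8,10,12,14,16-octaen-1-ol
Conditions: Bu3SnH (1.2 equiv), PdCl2(PPh3)2 (0.03 equiv), THF, 0 °C, dark; used at once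
Reagents that add atoms: tributyltin hydride, CCCC[SnH](CCCC)CCCC
Why: Palladium-catalysed hydrostannation is a syn addition and the propargylic hydroxyl steers tin to the proximal carbon (C9), so the C11 chain ends up cis to CH2OH as the E enone requires.

Step 16
Reactants: 26; 19
Product: 27 (3R,3'R,6'R)-3,19,3'-trihydroxy-7,8-dihydro-β,ε-caroten-8-one (siphonaxanthin, all-E; CNP0183826.2)
Conditions: Pd2(dba)3 (0.05 equiv), AsPh3 (0.4 equiv), CO (3 atm), THF, 45 °C, dark; crystallisation of the all-E isomer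
Reagents that add atoms: carbon monoxide, [C-]#[O+]
Why: Stille carbonylative cross-coupling (oxidative addition of the allylic chloride to zerovalent palladium, CO insertion at the primary terminus, transmetalation with the vinylstannane with retention) gives the β,γ-unsaturated dienone; no stereocentre is touched, and the ring double bond should stay unconjugated because conjugation would need an exocyclic alkene flanked by the gem-dimethyl and methyl groups.

**Compound list**

1 | 4-methylpent-3-en-2-one (mesityl oxide) | CC(C)=CC(C)=O | starting material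
2 | ethane-1,2-diyl bis(3-oxobutanoate) | CC(=O)CC(=O)OCCOC(=O)CC(C)=O | starting material
3 | ethane-1,2-diyl bis(2-acetyl-3,3-dimethyl-5-oxohexanoate) (bis-Michael adduct, stereoisomer mixture) | CC(=O)CC(C)(C)C(C(C)=O)C(=O)OCCOC(=O)C(C(C)=O)C(C)(C)CC(C)=O | intermediate
4 | ethane-1,2-diyl bis(2-hydroxy-2,6,6-trimethyl-4-oxocyclohexane-1-carboxylate) (bis-ketol, stereoisomer mixture) | CC1(O)CC(=O)CC(C)(C)C1C(=O)OCCOC(=O)C1C(C)(O)CC(=O)CC1(C)C | intermediate
5 | ethane-1,2-diyl bis(2,6,6-trimethyl-4-oxocyclohex-2-ene-1-carboxylate) (C1 epimers) | CC1=CC(=O)CC(C)(C)C1C(=O)OCCOC(=O)C1C(C)=CC(=O)CC1(C)C | intermediate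
6 | ethane-1,2-diyl bis[(4R)-4-hydroxy-2,6,6-trimethylcyclohex-2-ene-1-carboxylate] (C1 epimers) | CC1=C[C@H](O)CC(C)(C)C1C(=O)OCCOC(=O)C1C(C)=C[C@H](O)CC1(C)C | intermediate
7 | (1R,4R)-4-(hydroxymethyl)-3,5,5-trimethylcyclohex-2-en-1-ol (trans) | CC1=C[C@H](O)CC(C)(C)[C@H]1CO | intermediate
8 | (1R,4S)-4-(hydroxymethyl)-3,5,5-trimethylcyclohex-2-en-1-ol (cis) | CC1=C[C@H](O)CC(C)(C)[C@@H]1CO | intermediate
9 | (1R,4R)-4-hydroxy-2,6,6-trimethylcyclohex-2-ene-1-carbaldehyde | CC1=C[C@H](O)CC(C)(C)[C@H]1C=O | intermediate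
10 | ethyl (2E)-4-(diethoxyphosphoryl)-3-methylbut-2-enoate | CCOC(=O)/C=C(\C)CP(=O)(OCC)OCC | starting material
11 | lithium salt of the carbanion of 10 (lithiated at the carbon next to phosphorus) | CCOC(=O)/C=C(\C)[CH-]P(=O)(OCC)OCC.[Li+] | intermediate
12 | ethyl (2E,4E)-5-[(1R,4R)-4-hydroxy-2,6,6-trimethylcyclohex-2-en-1-yl]-3-methylpenta-2,4-dienoate | CC1=C[C@H](O)CC(C)(C)[C@H]1/C=C/C(C)=C/C(=O)OCC | intermediate
13 | (1R,4R)-4-[(1E,3E)-5-hydroxy-3-methylpenta-1,3-dien-1-yl]-3,5,5-trimethylcyclohex-2-en-1-ol | CC1=C[C@H](O)CC(C)(C)[C@H]1/C=C/C(C)=C/CO | intermediate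
14 | [(2E,4E)-5-[(1R,4R)-4-hydroxy-2,6,6-trimethylcyclohex-2-en-1-yl]-3-methylpenta-2,4-dien-1-yl]triphenylphosphonium bromide | CC1=C[C@H](O)CC(C)(C)[C@H]1/C=C/C(C)=C/C[P+](c1ccccc1)(c1ccccc1)c1ccccc1.[Br-] | intermediate
15 | (1S,4R)-4-hydroxy-2,6,6-trimethylcyclohex-2-ene-1-carbaldehyde (cis) | CC1=C[C@H](O)CC(C)(C)[C@@H]1C=O | intermediate
16 | (4S)-4-hydroxy-2,6,6-trimethylcyclohex-1-ene-1-carbaldehyde | O=CC1=C(C)C[C@H](O)CC1(C)C | intermediate
17 | (1R)-4-formyl-3,5,5-trimethylcyclohex-3-en-1-yl benzoate | O=CC1=C(C)C[C@@H](OC(=O)c2ccccc2)CC1(C)C | intermediate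
18 | (1R)-4-(hydroxymethyl)-3,5,5-trimethylcyclohex-3-en-1-ol | OCC1=C(C)C[C@@H](O)CC1(C)C | intermediate
19 | (1R)-4-(chloromethyl)-3,5,5-trimethylcyclohex-3-en-1-ol | ClCC1=C(C)C[C@@H](O)CC1(C)C | intermediate
20 | (2E,4E,6E)-2,7-dimethylocta-2,4,6-trienedial (C10-dialdehyde) | O=C/C(C)=C/C=C/C=C(C)/C=O | starting material
21 | (2E,4E,6E,8E)-9-iodo-2,7-dimethylnona-2,4,6,8-tetraenal | O=C/C(C)=C/C=C/C=C(C)/C=C/I | intermediate
22 | prop-2-yn-1-ol | C#CCO | starting material
23 | (2E,4E,6E,8E)-12-hydroxy-2,7-dimethyldodeca-2,4,6,8-tetraen-10-ynal | O=C/C(C)=C/C=C/C=C(C)/C=C/C#CCO | intermediate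
24 | [(2E,4E)-5-[(1R,4R)-4-hydroxy-2,6,6-trimethylcyclohex-2-en-1-yl]-3-methylpenta-2,4-dien-1-ylidene]triphenylphosphorane (ylide of 14) | CC1=C[C@H](O)CC(C)(C)[C@H]1/C=C/C(C)=C/C=P(c1ccccc1)(c1ccccc1)c1ccccc1 | intermediate
25 | (4E,6E,8E,10E,12E,14E,16E)-17-[(1R,4R)-4-hydroxy-2,6,6-trimethylcyclohex-2-en-1-yl]-6,11,15-trimethylheptadeca-4,6,8,10,12,14,16-heptaen-2-yn-1-ol | CC1=C[C@H](O)CC(C)(C)[C@H]1/C=C/C(C)=C/C=C/C(C)=C/C=C/C=C(C)/C=C/C#CCO | intermediate
26 | (2E,4E,6E,8E,10E,12E,14E,16E)-17-[(1R,4R)-4-hydroxy-2,6,6-trimethylcyclohex-2-en-1-yl]-6,11,15-trimethyl-2-(tributylstannyl)heptadeca-2,4,6,8,10,12,14,16-octaen-1-ol | CC1=C[C@H](O)CC(C)(C)[C@H]1/C=C/C(C)=C/C=C/C(C)=C/C=C/C=C(C)/C=C/C=C(\CO)[Sn](CCCC)(CCCC)CCCC | intermediate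
27 | (3R,3'R,6'R)-3,19,3'-trihydroxy-7,8-dihydro-β,ε-caroten-8-one (siphonaxanthin) | CC1=C[C@H](O)CC(C)(C)[C@H]1/C=C/C(C)=C/C=C/C(C)=C/C=C/C=C(C)/C=C/C=C(\CO)C(=O)CC1=C(C)C[C@@H](O)CC1(C)C | target

**Totals**

Total step count: 16. Longest linear sequence: 10 steps (1, 2, 3, 4, 5, 6, 7, 14, 15, 16).

**Three steps most likely to fail, with fallbacks**

Step 2 (catalyst control by the CBS reagent on a hindered, isophorone-like enone; any leakage lowers both the diastereomer and the enantiomer purity of 7 and 8). The fallback uses substrate control plus an enzymatic resolution and sets out from 5. NaOEt in ethanol transesterifies 5 to racemic ethyl 2,6,6-trimethyl-4-oxocyclohex-2-ene-1-carboxylate F1. LiBH(s-Bu)3 at -78 °C, attacking anti to the axial ring methyl, gives the racemic trans hydroxy ester F2. Burkholderia cepacia lipase with vinyl acetate acetylates the 4S enantiomer (Kazlauskas' rule) to the (1S,4S) acetate F3 and leaves the (1R,4R) hydroxy ester F4. LiAlH4 reduces F4 to 7, where the ε branch rejoins. LiAlH4 reduces F3 to the (1S,4S) diol F5, which under the conditions of step 8 passes through the (1S,4S) hydroxy aldehyde F6 to (4R)-4-hydroxy-2,6,6-trimethylcyclohex-1-ene-1-carbaldehyde F7; NaBH4 reduces F7 to 18, where the β branch rejoins, so steps 9 and 10 are not needed. If the lipase prefers the other enantiomer, acetate and alcohol simply change roles.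

Step 15 (the polyene conjugated to the alkyne may pull tin to C10 instead of C9). The fallback makes a carbonyl group direct the addition and sets out from 25. TEMPO/PhI(OAc)2 oxidises the propargylic alcohol to the ynal F8; Bu3SnH with Pd(PPh3)4 then adds syn with tin α to the carbonyl, giving the 2-stannyl enal F9; NaBH4/CeCl3·7H2O reduces the aldehyde and the route is back at 26.

Step 16 (direct coupling without CO, β-hydride loss from the hindered π-allyl complex, or slow transmetalation of the α-branched stannane). The fallback makes the acyl electrophile first and sets out from 19. Thiocarbonylation (Pd(PPh3)4, CO 10 atm, ethanethiol, i-Pr2NEt, THF, 50 °C) gives S-ethyl [(4R)-4-hydroxy-2,6,6-trimethylcyclohex-1-en-1-yl]ethanethioate F10. Liebeskind–Srogl coupling of F10 with 26 (Pd2(dba)3, tri(2-furyl)phosphine, copper thiophene-2-carboxylate CuO2C(C4H3S), THF, rt) then gives the ketone, and the route is back at 27.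

**Further compounds**

F1 | step 2 | ethyl 2,6,6-trimethyl-4-oxocyclohex-2-ene-1-carboxylate (racemic) | CCOC(=O)C1C(C)=CC(=O)CC1(C)C
F2 | step 2 | ethyl trans-4-hydroxy-2,6,6-trimethylcyclohex-2-ene-1-carboxylate (racemic; (1R,4R) and (1S,4S)) | CC1=C[C@H](O)CC(C)(C)[C@H]1C(=O)OCC.CC1=C[C@@H](O)CC(C)(C)[C@@H]1C(=O)OCC
F3 | step 2 | ethyl (1S,4S)-4-acetoxy-2,6,6-trimethylcyclohex-2-ene-1-carboxylate | CC1=C[C@@H](OC(C)=O)CC(C)(C)[C@@H]1C(=O)OCC
F4 | step 2 | ethyl (1R,4R)-4-hydroxy-2,6,6-trimethylcyclohex-2-ene-1-carboxylate | CC1=C[C@H](O)CC(C)(C)[C@H]1C(=O)OCC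
F5 | step 2 | (1S,4S)-4-(hydroxymethyl)-3,5,5-trimethylcyclohex-2-en-1-ol | CC1=C[C@@H](O)CC(C)(C)[C@@H]1CO
F6 | step 2 | (1S,4S)-4-hydroxy-2,6,6-trimethylcyclohex-2-ene-1-carbaldehyde | CC1=C[C@@H](O)CC(C)(C)[C@@H]1C=O
F7 | step 2 | (4R)-4-hydroxy-2,6,6-trimethylcyclohex-1-ene-1-carbaldehyde | O=CC1=C(C)C[C@@H](O)CC1(C)C
F8 | step 15 | (4E,6E,8E,10E,12E,14E,16E)-17-[(1R,4R)-4-hydroxy-2,6,6-trimethylcyclohex-2-en-1-yl]-6,11,15-trimethylheptadeca-4,6,8,10,12,14,16-heptaen-2-ynal | CC1=C[C@H](O)CC(C)(C)[C@H]1/C=C/C(C)=C/C=C/C(C)=C/C=C/C=C(C)/C=C/C#CC=O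
F9 | step 15 | (2E,4E,6E,8E,10E,12E,14E,16E)-17-[(1R,4R)-4-hydroxy-2,6,6-trimethylcyclohex-2-en-1-yl]-6,11,15-trimethyl-2-(tributylstannyl)heptadeca-2,4,6,8,10,12,14,16-octaenal | CC1=C[C@H](O)CC(C)(C)[C@H]1/C=C/C(C)=C/C=C/C(C)=C/C=C/C=C(C)/C=C/C=C(\C=O)[Sn](CCCC)(CCCC)CCCC
F10 | step 16 | S-ethyl [(4R)-4-hydroxy-2,6,6-trimethylcyclohex-1-en-1-yl]ethanethioate | CCSC(=O)CC1=C(C)C[C@@H](O)CC1(C)C
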